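**Retrosynthetic overview**
1. The target is (13E)-3α,6β,19-trihydroxylabda-8,13-dien-15-oic acid (3R,4S,5R,6R,10S). The plan rests on the tetrasubstituted C8=C9 alkene of ring B, which carries methyl C17 and chain carbon C11 and stands next to quaternary C10 (C20). That pattern is what remains when methyl but-2-ynoate adds across C7 and C10 of a ring-A 1-vinylcyclohexene (C10=C5–C6=C7).
2. Ring A is made first from 2-methylcyclohexane-1,3-dione: hydroxymethylation gives C19, enzymatic desymmetrisation sets C3 and C4, methylation gives C20, enol triflate and vinylation give C6 and C7. Ring B is then closed by the Diels–Alder reaction (bonds C7–C8 and C9–C10, stereocentre C10).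
3. The two ring-A oxygens are left untied, and C3 is carried in its final 3α configuration as a silyl ether trans to C19. A cis-fused 3,19-acetal would sit oxygen-axial, hold C19 pseudoequatorial and turn the dienophile to the β face. The trans bis-silyl ether should react through its diaxial conformer (C19 axial on the β face), which leaves the α face open. The weak dienophile is activated with EtAlCl2 so that the cycloaddition runs cold.
4. After ring B: α-face hydroboration of Δ5 (5α-H), oxidation and α-face hydride addition give the 6β-alcohol. The C11 ester is extended through the allylic bromide, acetoacetate alkylation and Horner–Wadsworth–Emmons olefination (C13=C14, E). Desilylation and saponification finish the route.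

Key step: step 8

Assumption: a ketoreductase that reduces dione 4 to the (2S,3R)-hydroxy ketone 5 (hydroxyl cis to the ring methyl) is taken to be found in a commercial screening panel. Labdane numbering (C1–C20) is used for all intermediates, and TBS stands for tert-butyldimethylsilyl.

**Step 1**
Reactants: 1 2-methylcyclohexane-1,3-dione; 2 formaldehyde
Product: 3 2-(hydroxymethyl)-2-methylcyclohexane-1,3-dione
Conditions: 37% aq. CH2O (3 equiv), H2O, rt
Reagents that add atoms: none
Why: Aldol-type hydroxymethylation of the enolised 1,3-dione at C2 gives the quaternary, non-enolisable adduct, and the excess of formaldehyde holds the equilibrium on the product side.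

**Step 2**
Reactants: 3 2-(hydroxymethyl)-2-methylcyclohexane-1,3-dione
Product: 4 2-[(TBS-oxy)methyl]-2-methylcyclohexane-1,3-dione
Conditions: TBSCl, imidazole, CH2Cl2, 0 °C → rt
Reagents that add atoms: tert-butyldimethylsilyl chloride, CC(C)(C)[Si](C)(C)Cl
Why: Imidazole-mediated silylation of the primary alcohol blocks retro-aldol loss of formaldehyde in the buffered enzymatic step and installs the bulky C19 ether.

**Step 3**
Reactants: 4 2-[(TBS-oxy)methyl]-2-methylcyclohexane-1,3-dione
Product: 5 (2S,3R)-2-[(TBS-oxy)methyl]-3-hydroxy-2-methylcyclohexan-1-one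
Conditions: ketoreductase (NADPH-dependent, chosen by screening), NADP+ (cat.), i-PrOH (10% v/v), KH2PO4/K2HPO4 buffer pH 7.0, 30 °C
Reagents that add atoms: none
Why: In this enzymatic desymmetrising ketone reduction, hydride is delivered to one face of one of the two enantiotopic carbonyls, which sets C3 (R, hydroxyl cis to the ring methyl and trans to CH2OTBS) and with it the quaternary C4 (S).

**Step 4**
Reactants: 5 (2S,3R)-2-[(TBS-oxy)methyl]-3-hydroxy-2-methylcyclohexan-1-one
Product: 6 (2S,3R)-3-(TBS-oxy)-2-[(TBS-oxy)methyl]-2-methylcyclohexan-1-one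
Conditions: TBSOTf, 2,6-lutidine, CH2Cl2, −78 → 0 °C
Reagents that add atoms: tert-butyldimethylsilyl trifluoromethanesulfonate, CC(C)(C)[Si](C)(C)OS(=O)(=O)C(F)(F)F
Why: Silylation of the hindered secondary alcohol with the silyl triflate proceeds without touching a stereocentre and gives the trans-disposed pair of bulky ethers used in step 8.

**Step 5**
Reactants: 6 (2S,3R)-3-(TBS-oxy)-2-[(TBS-oxy)methyl]-2-methylcyclohexan-1-one
Product: 8 (2S,3R,6RS)-3-(TBS-oxy)-2-[(TBS-oxy)methyl]-2,6-dimethylcyclohexan-1-one, via lithium enolate 7 (not isolated)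
Conditions: LiN(i-Pr)2, THF, −78 °C; MeI, −78 → 0 °C
Reagents that add atoms: iodomethane, CI
Why: Only C6 of the ketone (labdane C10) carries α-hydrogens, so enolate alkylation by SN2 gives a single regioisomer; the new centre is a mixture that becomes planar in step 6.

**Step 6**
Reactants: 8 (2S,3R,6RS)-3-(TBS-oxy)-2-[(TBS-oxy)methyl]-2,6-dimethylcyclohexan-1-one
Product: 10 (5R,6S)-5-(TBS-oxy)-6-[(TBS-oxy)methyl]-2,6-dimethylcyclohex-1-en-1-yl trifluoromethanesulfonate, via potassium enolate 9 (not isolated)
Conditions: KN(SiMe3)2, THF, −78 → 0 °C; PhNTf2, −78 °C → rt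
Reagents that add atoms: N-phenylbis(trifluoromethanesulfonimide), O=S(=O)(N(c1ccccc1)S(=O)(=O)C(F)(F)F)C(F)(F)F
Why: The one remaining α-hydrogen is on the methyl-bearing carbon, so deprotonation can only give the tetrasubstituted enolate, which is O-sulfonylated (enol triflate formation).

**Step 7**
Reactants: 10 the enol triflate; 11 tributyl(vinyl)stannane
Product: 12 ring-A diene, tert-butyl{[(1S,6R)-6-(TBS-oxy)-2-ethenyl-1,3-dimethylcyclohex-2-en-1-yl]methoxy}dimethylsilane (labdane: C10=C5–C6=C7, 3α-OTBS, 19-OTBS)
Conditions: Pd(PPh3)4 (5 mol%), LiCl (3 equiv), THF, 65 °C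
Reagents that add atoms: none
Why: Stille coupling (oxidative addition of the enol triflate, chloride-assisted transmetalation, reductive elimination) is established for hindered cyclohexenyl triflates and gives the diene without touching C3 or C4.

**Step 8**
Reactants: 12 ring-A diene; 13 methyl but-2-ynoate
Product: 14 methyl 3α,19-bis(TBS-oxy)-12,13,14,15,16-pentanorlabda-5,8-dien-11-oate (3R,4S,10S; C9 CO2Me, C8 methyl, C10 β-methyl)
Conditions: 13 (3 equiv), EtAlCl2 (0.5 equiv), CH2Cl2, −20 °C → rt
Reagents that add atoms: none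
Why: EtAlCl2 bound to the ester carbonyl of 13 lowers its LUMO, and a concerted but asynchronous [4+2] cycloaddition follows in which the unsubstituted diene terminus C7 bonds to the β-carbon (C8) ahead of the bond from the fully substituted terminus C10 to the α-carbon (C9); the closest known reaction type is the Diels–Alder reaction of 2,6,6-trisubstituted 1-vinylcyclohexenes with acetylenic esters used for drimane decalins, here Lewis-acid promoted because a but-2-ynoate is a far weaker dienophile than an acetylenedicarboxylate. Ring B closes as a six-membered cyclohexa-1,4-diene by suprafacial 4π+2π addition across C7 and C10 of the s-cis diene, and its C8=C9 bond is already the tetrasubstituted alkene of the target. The regiochemistry needed (C11 on C9, C17 on C8) follows from the largest HOMO coefficient at C7, from the tertiary allylic cation character that builds up at C10, and from the largest LUMO coefficient at the β-carbon of the complexed ynoate. The only new stereocentre is C10, fixed by the face of ring A that is attacked: in the product-like chair of ring A the new C9–C10 bond is equatorial and C20 becomes axial, syn to whichever substituent of C4 is axial, so attack on the α face, anti to a pseudoaxial C19, gives C20 β. The precursor is shaped to react through that conformer: the 3α-silyloxy group and the C19 silyloxymethyl group are trans, and their diaxial arrangement avoids the gauche contact of the two bulky ethers and keeps the larger CH2OSi group out of the pseudoequatorial site that eclipses the vinyl group, whereas a cyclic 3,19-acetal would hold C19 pseudoequatorial and open the wrong face. The low temperature allowed by the Lewis acid lets this modest conformational preference count and avoids the thermal 1,5-hydrogen shift from C20 to C7 that threatens the cis-substituted diene on long heating.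

**Step 9**
Reactants: 14 the 5,8-diene ester
Product: 16 methyl 3α,19-bis(TBS-oxy)-6α-hydroxy-12,13,14,15,16-pentanorlabd-8-en-11-oate (5α-H), via C6 alkylborane 15 (not isolated)
Conditions: BH3·THF (3 equiv), THF, 0 °C → rt; then 3 M NaOH, 30% H2O2, 0 °C
Reagents that add atoms: hydrogen peroxide, OO
Why: In the hydroboration–oxidation, syn addition of B–H to the trisubstituted Δ5 alkene puts boron on C6 and hydrogen on C5 from the α face, because the β face is closed by the syn-axial groups C20 and C19; oxidation with retention gives the 6α-alcohol and the trans ring fusion, while the tetrasubstituted conjugated C8=C9 bond does not react.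

**Step 10**
Reactants: 16 the 6α-alcohol
Product: 17 methyl 3α,19-bis(TBS-oxy)-6-oxo-12,13,14,15,16-pentanorlabd-8-en-11-oate (5α-H)
Conditions: Dess–Martin periodinane, NaHCO3, CH2Cl2, 0 °C → rt
Reagents that add atoms: none
Why: Dess–Martin oxidation under buffered, non-basic conditions should keep the β,γ-unsaturated ketone out of conjugation and leave C5 unepimerised.

**Step 11**
Reactants: 17 the 6-ketone
Product: 18 3α,19-bis(TBS-oxy)-12,13,14,15,16-pentanorlabd-8-ene-6β,11-diol
Conditions: i-Bu2AlH (5 equiv), CH2Cl2, −78 → 0 °C; aq. potassium sodium tartrate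
Reagents that add atoms: none
Why: In this hydride reduction the ketone is attacked from the open α (equatorial) side because C20 and C19 block the β side, which gives the axial 6β-alcohol, and the same non-basic reagent reduces the hindered enoate 1,2 to the C11 allylic alcohol.

**Step 12**
Reactants: 18 the 6β,11-diol
Product: 20 11-bromo-3α,19-bis(TBS-oxy)-12,13,14,15,16-pentanorlabd-8-en-6β-ol, via C11 mesylate 19 (not isolated)
Conditions: MsCl (1.1 equiv), Et3N, CH2Cl2, −40 °C; then LiBr, THF, −40 → 0 °C; used crude
Reagents that add atoms: lithium bromide, [Li+].[Br-]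
Why: The primary allylic alcohol is mesylated selectively (the axial 6β-hydroxyl between C19 and C20 is too hindered) and bromide displaces the mesylate by SN2.

**Step 13**
Reactants: 20 the allylic bromide; 21 ethyl sodioacetoacetate (sodium enolate of ethyl acetoacetate, commercial salt)
Product: 22 ethyl 3α,19-bis(TBS-oxy)-6β-hydroxy-13-oxo-14,15-dinorlabd-8-ene-12-carboxylate (C12 epimers; C11H2–CH(COCH3)CO2Et)
Conditions: 21 (3 equiv), THF–DMF, 0 °C → rt
Reagents that add atoms: none
Why: Acetoacetic ester alkylation by SN2 attack of the stabilised enolate on the primary allylic bromide forms C11–C12; SN2′ attack would have to occur at fully substituted C8, and the weakly basic enolate leaves the free hydroxyl alone.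

**Step 14**
Reactants: 22 the β-keto ester
Product: 23 3α,19-bis(TBS-oxy)-6β-hydroxy-14,15-dinorlabd-8-en-13-one
Conditions: LiCl, H2O (2 equiv), DMSO, 140 °C
Reagents that add atoms: none
Why: Krapcho dealkoxycarbonylation removes the ester group under neutral conditions that the silyl ethers and the free hydroxyl tolerate, leaving the methyl ketone (C13, C16).

**Step 15**
Reactants: 23 the methyl ketone; 24 triethyl phosphonoacetate
Product: 25 ethyl (13E)-3α,19-bis(TBS-oxy)-6β-hydroxylabda-8,13-dien-15-oate
Conditions: 24 (4 equiv), NaH (3.8 equiv), THF, 0 → 50 °C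
Reagents that add atoms: none
Why: Horner–Wadsworth–Emmons olefination of the methyl ketone should favour the E enoate (ester trans to the larger CH2 chain); the minor Z isomer is removed by chromatography.

**Step 16**
Reactants: 25 the bis-silyl enoate
Product: 26 ethyl (13E)-3α,6β,19-trihydroxylabda-8,13-dien-15-oate
Conditions: 48% aq. HF, MeCN, 0 °C → rt
Reagents that add atoms: none
Why: Fluoride-driven cleavage of both silyl ethers (Si–F bond formation) under mildly acidic conditions leaves the ester, both alkenes and all stereocentres untouched.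

**Step 17**
Reactants: 26 the triol ester
Product: 27 (13E)-3α,6β,19-trihydroxylabda-8,13-dien-15-oic acid
Conditions: LiOH·H2O, THF–MeOH–H2O, 40 °C; then 1 M HCl to pH 3
Reagents that add atoms: lithium hydroxide, [Li+].[OH-]
Why: Ester saponification (acyl substitution by hydroxide) and acidification give the acid without touching a stereocentre.

**Compound list**
1 | 2-methylcyclohexane-1,3-dione | CC1C(=O)CCCC1=O | starting material
2 | formaldehyde | C=O | starting material
3 | 2-(hydroxymethyl)-2-methylcyclohexane-1,3-dione | CC1(CO)C(=O)CCCC1=O | intermediate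
4 | 2-[(TBS-oxy)methyl]-2-methylcyclohexane-1,3-dione | CC1(CO[Si](C)(C)C(C)(C)C)C(=O)CCCC1=O | intermediate
5 | (2S,3R)-2-[(TBS-oxy)methyl]-3-hydroxy-2-methylcyclohexan-1-one | O=C1CCC[C@@H](O)[C@]1(C)CO[Si](C)(C)C(C)(C)C | intermediate
6 | (2S,3R)-3-(TBS-oxy)-2-[(TBS-oxy)methyl]-2-methylcyclohexan-1-one | O=C1CCC[C@@H](O[Si](C)(C)C(C)(C)C)[C@]1(C)CO[Si](C)(C)C(C)(C)C | intermediate
7 | lithium enolate of 6 (not isolated) | [Li]OC1=CCC[C@@H](O[Si](C)(C)C(C)(C)C)[C@]1(C)CO[Si](C)(C)C(C)(C)C | intermediate
8 | (2S,3R,6RS)-3-(TBS-oxy)-2-[(TBS-oxy)methyl]-2,6-dimethylcyclohexan-1-one | CC1CC[C@@H](O[Si](C)(C)C(C)(C)C)[C@](C)(CO[Si](C)(C)C(C)(C)C)C1=O | intermediate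
9 | potassium enolate of 8, tetrasubstituted (not isolated) | [K]OC1=C(C)CC[C@@H](O[Si](C)(C)C(C)(C)C)[C@]1(C)CO[Si](C)(C)C(C)(C)C | intermediate
10 | (5R,6S)-5-(TBS-oxy)-6-[(TBS-oxy)methyl]-2,6-dimethylcyclohex-1-en-1-yl trifluoromethanesulfonate | O=S(=O)(OC1=C(C)CC[C@@H](O[Si](C)(C)C(C)(C)C)[C@]1(C)CO[Si](C)(C)C(C)(C)C)C(F)(F)F | intermediate
11 | tributyl(vinyl)stannane | C=C[Sn](CCCC)(CCCC)CCCC | starting material
12 | ring-A diene, tert-butyl{[(1S,6R)-6-(TBS-oxy)-2-ethenyl-1,3-dimethylcyclohex-2-en-1-yl]methoxy}dimethylsilane | C=CC1=C(C)CC[C@@H](O[Si](C)(C)C(C)(C)C)[C@]1(C)CO[Si](C)(C)C(C)(C)C | intermediate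
13 | methyl but-2-ynoate | CC#CC(=O)OC | starting material
14 | methyl 3α,19-bis(TBS-oxy)-12,13,14,15,16-pentanorlabda-5,8-dien-11-oate (3R,4S,10S) | CC1=C(C(=O)OC)[C@@]2(C)CC[C@@H](O[Si](C)(C)C(C)(C)C)[C@](C)(CO[Si](C)(C)C(C)(C)C)C2=CC1 | intermediate
15 | C6 alkylborane from 14 (5α-H, 6α-BH2; not isolated) | CC1=C(C(=O)OC)[C@@]2(C)CC[C@@H](O[Si](C)(C)C(C)(C)C)[C@](C)(CO[Si](C)(C)C(C)(C)C)[C@@H]2[C@@H](B)C1 | intermediate
16 | methyl 3α,19-bis(TBS-oxy)-6α-hydroxy-12,13,14,15,16-pentanorlabd-8-en-11-oate | CC1=C(C(=O)OC)[C@@]2(C)CC[C@@H](O[Si](C)(C)C(C)(C)C)[C@](C)(CO[Si](C)(C)C(C)(C)C)[C@@H]2[C@@H](O)C1 | intermediate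
17 | methyl 3α,19-bis(TBS-oxy)-6-oxo-12,13,14,15,16-pentanorlabd-8-en-11-oate | CC1=C(C(=O)OC)[C@@]2(C)CC[C@@H](O[Si](C)(C)C(C)(C)C)[C@](C)(CO[Si](C)(C)C(C)(C)C)[C@@H]2C(=O)C1 | intermediate
18 | 3α,19-bis(TBS-oxy)-12,13,14,15,16-pentanorlabd-8-ene-6β,11-diol | CC1=C(CO)[C@@]2(C)CC[C@@H](O[Si](C)(C)C(C)(C)C)[C@](C)(CO[Si](C)(C)C(C)(C)C)[C@@H]2[C@H](O)C1 | intermediate
19 | C11 methanesulfonate of 18 (not isolated) | CC1=C(COS(C)(=O)=O)[C@@]2(C)CC[C@@H](O[Si](C)(C)C(C)(C)C)[C@](C)(CO[Si](C)(C)C(C)(C)C)[C@@H]2[C@H](O)C1 | intermediate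
20 | 11-bromo-3α,19-bis(TBS-oxy)-12,13,14,15,16-pentanorlabd-8-en-6β-ol | CC1=C(CBr)[C@@]2(C)CC[C@@H](O[Si](C)(C)C(C)(C)C)[C@](C)(CO[Si](C)(C)C(C)(C)C)[C@@H]2[C@H](O)C1 | intermediate
21 | ethyl sodioacetoacetate | CCOC(=O)C=C(C)[O-].[Na+] | starting material
22 | ethyl 3α,19-bis(TBS-oxy)-6β-hydroxy-13-oxo-14,15-dinorlabd-8-ene-12-carboxylate (C12 epimers) | CC1=C(CC(C(C)=O)C(=O)OCC)[C@@]2(C)CC[C@@H](O[Si](C)(C)C(C)(C)C)[C@](C)(CO[Si](C)(C)C(C)(C)C)[C@@H]2[C@H](O)C1 | intermediate
23 | 3α,19-bis(TBS-oxy)-6β-hydroxy-14,15-dinorlabd-8-en-13-one | CC1=C(CCC(C)=O)[C@@]2(C)CC[C@@H](O[Si](C)(C)C(C)(C)C)[C@](C)(CO[Si](C)(C)C(C)(C)C)[C@@H]2[C@H](O)C1 | intermediate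
24 | triethyl phosphonoacetate | CCOC(=O)CP(=O)(OCC)OCC | starting material
25 | ethyl (13E)-3α,19-bis(TBS-oxy)-6β-hydroxylabda-8,13-dien-15-oate | CC1=C(CC/C(C)=C/C(=O)OCC)[C@@]2(C)CC[C@@H](O[Si](C)(C)C(C)(C)C)[C@](C)(CO[Si](C)(C)C(C)(C)C)[C@@H]2[C@H](O)C1 | intermediate
26 | ethyl (13E)-3α,6β,19-trihydroxylabda-8,13-dien-15-oate | CC1=C(CC/C(C)=C/C(=O)OCC)[C@@]2(C)CC[C@@H](O)[C@](C)(CO)[C@@H]2[C@H](O)C1 | intermediate
27 | (13E)-3α,6β,19-trihydroxylabda-8,13-dien-15-oic acid (3R,4S,5R,6R,10S), CNP0246116.2 | CC1=C(CC/C(C)=C/C(=O)O)[C@@]2(C)CC[C@@H](O)[C@](C)(CO)[C@@H]2[C@H](O)C1 | target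

**Step count**
Total steps: 17. Longest linear sequence: 17 steps (1 → 27).

**Steps most likely to fail**

Step 8 (Diels–Alder reaction). The face preference rests on a conformational equilibrium of ring A and may be small, so part of the material may react through the diequatorial conformer and give the C10 epimer. Under Lewis-acid activation the bond formation may also become stepwise and leak into proton loss from the allylic cation, four-membered ring closure or loss of a silyl ether. Fallback: the cycloaddition is run as a purely thermal, concerted process with a stronger dienophile, and the C8 methyl is introduced afterwards. Diene 12 and methyl 3-bromopropiolate (made from methyl propiolate, N-bromosuccinimide and cat. AgNO3) are heated in toluene at 60–80 °C without Lewis acid. The same regiochemical rules put the bromine-bearing carbon on C7 and should give methyl 8-bromo-3α,19-bis(TBS-oxy)-12,13,14,15,16,17-hexanorlabda-5,8-dien-11-oate F1. Addition–elimination of Me2CuLi (Et2O, −78 °C) on this β-bromo enoate replaces bromine by methyl C17 and comes back to the route at 14.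

Step 3 (enzymatic desymmetrisation). No enzyme of the panel may combine the needed choice between the two carbonyls with hydride delivery syn to the silyloxymethyl group, which is the less common sense; the cis diastereomer or low conversion would result. Fallback: a reagent-controlled reduction with diastereomer separation and recycling. Dione 4 is treated with (S)-Me-CBS-oxazaborolidine (cat.) and BH3·SMe2 in THF at −20 °C. The catalyst should give the (R)-carbinol at whichever carbonyl it reduces, so the product is a pair of diastereomers: 5 and (2R,3R)-2-[(TBS-oxy)methyl]-3-hydroxy-2-methylcyclohexan-1-one F2 (hydroxyl cis to CH2OTBS). They are separated by chromatography, F2 is oxidised back to 4 with Dess–Martin periodinane and recycled, and the route is rejoined at 5.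

Step 12 (allylic bromide). The mesylate or bromide next to the tetrasubstituted alkene may ionise (elimination to dienes, allylic transposition), and the SN2 alkylation of step 13 at a carbon flanked by quaternary C10 may be slow. Fallback: the C11–C12 bond is made by olefination instead of alkylation. Diol 18 is oxidised with MnO2 (CH2Cl2, rt), which touches only the allylic alcohol and gives 3α,19-bis(TBS-oxy)-6β-hydroxy-12,13,14,15,16-pentanorlabd-8-en-11-al F3. Horner–Wadsworth–Emmons reaction with dimethyl (2-oxopropyl)phosphonate and NaH (THF) gives (11E)-3α,19-bis(TBS-oxy)-6β-hydroxy-14,15-dinorlabda-8,11-dien-13-one F4. Conjugate reduction with [(Ph3P)CuH]6 (THF, H2O, rt) saturates C11=C12 only, since C8 is fully substituted, and comes back to the route at 23; this replaces steps 12–14.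

**Further compounds**
F1 | step 8 | methyl 8-bromo-3α,19-bis(TBS-oxy)-12,13,14,15,16,17-hexanorlabda-5,8-dien-11-oate | BrC1=C(C(=O)OC)[C@@]2(C)CC[C@@H](O[Si](C)(C)C(C)(C)C)[C@](C)(CO[Si](C)(C)C(C)(C)C)C2=CC1
F2 | step 3 | (2R,3R)-2-[(TBS-oxy)methyl]-3-hydroxy-2-methylcyclohexan-1-one | O=C1CCC[C@@H](O)[C@@]1(C)CO[Si](C)(C)C(C)(C)C
F3 | step 12 | 3α,19-bis(TBS-oxy)-6β-hydroxy-12,13,14,15,16-pentanorlabd-8-en-11-al | CC1=C(C=O)[C@@]2(C)CC[C@@H](O[Si](C)(C)C(C)(C)C)[C@](C)(CO[Si](C)(C)C(C)(C)C)[C@@H]2[C@H](O)C1
F4 | step 12 | (11E)-3α,19-bis(TBS-oxy)-6β-hydroxy-14,15-dinorlabda-8,11-dien-13-one | CC1=C(/C=C/C(C)=O)[C@@]2(C)CC[C@@H](O[Si](C)(C)C(C)(C)C)[C@](C)(CO[Si](C)(C)C(C)(C)C)[C@@H]2[C@H](O)C1
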